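The non-aromatic ring (the cyclohexadienone that holds the quaternary carbon) is cut at two bonds: ring C=O carbon to methyl-bearing carbon, and bridge-bearing carbon to the enol carbon next to the quaternary centre. Its 1,3,5-oxygen pattern makes the two-carbon piece an ynol ether. A Danheiser-type annulation of ethoxyacetylene with a 4,4-disubstituted 3-ethoxy-2-methylcyclobutenone therefore builds the ring in one operation and creates the quaternary stereocentre as the terminus of a 6π closure. A neighbouring silyloxy stereocentre (the masked isobutyryl ketone, from Noyori hydrogenation) steers this closure and makes the epimers separable. Oxidation and hydrolysis give the chiral trione, which is joined to 3-prenylphlorisobutyrophenone by a one-carbon Mannich/quinone methide coupling.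

Key step: step 6

Assumption: the sense of 1,2-induction in the ring closure of step 6 is taken from an A(1,3)-strain model (the ketene carbon adds anti to isopropyl); should the other C-6 epimer prevail, the (S)-BINAP catalyst in step 1 would give the matching series through the same steps.

Step 1
Reactants: 1 ethyl 4-methyl-3-oxopentanoate
Product: 2 ethyl (S)-3-hydroxy-4-methylpentanoate
Conditions: H2 (50 bar), RuCl2[(R)-BINAP] (0.1 mol%), EtOH, 50 °C
Reagents that add atoms: none
Why: Noyori asymmetric hydrogenation of a β-keto ester; the (R)-BINAP complex of divalent ruthenium should deliver hydrogen to one face of the chelated ketone and set the carbinol centre (S here because isopropyl outranks CH2CO2Et).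

Step 2
Reactants: 2 ethyl (S)-3-hydroxy-4-methylpentanoate; 3 prenyl bromide (1-bromo-3-methylbut-2-ene)
Product: 4 ethyl (2R,3R)-3-hydroxy-4-methyl-2-(3-methylbut-2-en-1-yl)pentanoate
Conditions: LiN(iPr)2 (2.2 equiv), THF, −78 to −20 °C; then 3 (1.3 equiv), DMPU, −78 to 0 °C
Reagents that add atoms: none
Why: Fráter–Seebach alkylation; the chelated alkoxide–enolate dianion should be alkylated anti to the carbinol substituent, and the C-2 centre is of no consequence because it becomes the ketene carbon in step 5.

Step 3
Reactants: 4 ethyl (2R,3R)-3-hydroxy-4-methyl-2-(3-methylbut-2-en-1-yl)pentanoate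
Product: 5 (2R,3R)-3-hydroxy-4-methyl-2-(3-methylbut-2-en-1-yl)pentanoic acid
Conditions: LiOH, THF/MeOH/H2O, 40 °C; then 1 M HCl to pH 3
Reagents that add atoms: lithium hydroxide, [Li+].[OH-]
Why: ester saponification; the free β-hydroxy carboxylate should not undergo retro-aldol at this temperature and the carbinol centre is untouched.

Step 4
Reactants: 5 (2R,3R)-3-hydroxy-4-methyl-2-(3-methylbut-2-en-1-yl)pentanoic acid
Product: 7 (2R,3R)-4-methyl-2-(3-methylbut-2-en-1-yl)-3-(triethylsilyloxy)pentanoic acid, via silyl ester 6 (not isolated)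
Conditions: Et3SiOTf (2.3 equiv), 2,6-lutidine, CH2Cl2, −40 to 0 °C; then H2O/THF, 23 °C; pH 5 buffer
Reagents that add atoms: triethylsilyl trifluoromethanesulfonate, CC[Si](CC)(CC)OS(=O)(=O)C(F)(F)F
Why: persilylation followed by selective hydrolysis of the labile silyl ester should leave the hindered secondary silyl ether in place.

Step 5
Reactants: 7 (2R,3R)-4-methyl-2-(3-methylbut-2-en-1-yl)-3-(triethylsilyloxy)pentanoic acid; 8 1-ethoxyprop-1-yne
Product: 11 3-ethoxy-2-methyl-4-(3-methylbut-2-en-1-yl)-4-[(R)-2-methyl-1-(triethylsilyloxy)propyl]cyclobut-2-en-1-one (both C-4 epimers), via acid chloride 9 (not isolated), via ketene 10 (not isolated)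
Conditions: 1-chloro-N,N,2-trimethylprop-1-en-1-amine (1.2 equiv), CH2Cl2, 0 to 23 °C; then 8 (3 equiv), Et3N (2.5 equiv), MeCN, 50 °C
Reagents that add atoms: none
Why: neutral acid chloride formation (Ghosez reagent) spares the silyl ether, and dehydrochlorination gives a dialkylketene that should undergo ketene–ynol ether [2+2] cycloaddition with the carbonyl carbon bonding to the methyl-bearing alkyne carbon; ring C-4 forms as both epimers, which converge in step 6.

Step 6
Reactants: 11 3-ethoxy-2-methyl-4-(3-methylbut-2-en-1-yl)-4-[(R)-2-methyl-1-(triethylsilyloxy)propyl]cyclobut-2-en-1-one; 12 ethoxyacetylene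
Product: 16 (S)-3,5-diethoxy-4-methyl-6-(3-methylbut-2-en-1-yl)-6-[(R)-2-methyl-1-(triethylsilyloxy)propyl]cyclohexa-2,4-dien-1-one, via vinylketene 13 (not isolated), via alkenylcyclobutenone 14 (not isolated), via dienylketene 15 (not isolated)
Conditions: 12 (5 equiv), toluene, sealed tube, 90 °C, dark; chromatography on SiO2 to separate the C-6 epimers
Reagents that add atoms: none
Why: Heating opens 11 (4π electrocyclic) to vinylketene 13, whose ketene C=C adds ethoxyacetylene in a regioselective [2+2] (ketene carbonyl carbon to the unsubstituted alkyne carbon, ketene α-carbon to the ethoxy-bearing carbon) to give 14; a second 4π opening gives dienylketene 15, and a 6π electrocyclisation returns the carbonyl carbon to the fully substituted terminus. The closest known reaction is the Danheiser benzannulation of cyclobutenones with alkoxy- or siloxyalkynes, here stopped at the 2,4-cyclohexadienone because the terminus is quaternary. The one ring that is closed, the six-membered dienone, forms by thermal disrotatory 6π electrocyclisation of 15. The new stereocentre C-6 is set in this closure under 1,2-induction from the (R)-silyloxy centre: with its C–H eclipsing the enol ether double bond (A(1,3) strain) the ketene carbon should add anti to isopropyl, which leads to the same C-6 configuration from either alkene geometry of 13, and because the two C-6 epimers are diastereomers the unwanted one is removed on silica. Regiochemistry follows from the ketene/ynol ether polarity; the ketone is carried as a silyl ether because a 4-acylcyclobutenone would close to an α-pyrone; the ynol ether, far more ketenophilic than a trisubstituted alkene and used in excess, should outrun intramolecular ketene–prenyl cycloaddition; and 90 °C is chosen to keep the 6-prenyl dienone out of Cope and retro-Claisen shifts.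

Step 7
Reactants: 16 (S)-3,5-diethoxy-4-methyl-6-(3-methylbut-2-en-1-yl)-6-[(R)-2-methyl-1-(triethylsilyloxy)propyl]cyclohexa-2,4-dien-1-one
Product: 17 (S)-3,5-diethoxy-6-[(R)-1-hydroxy-2-methylpropyl]-4-methyl-6-(3-methylbut-2-en-1-yl)cyclohexa-2,4-dien-1-one
Conditions: HF·pyridine, pyridine, THF, 0 °C
Reagents that add atoms: none
Why: buffered acidic fluoride desilylation frees the carbinol without forming an alkoxide (which would trigger retro-aldol aromatisation), and the anhydrous medium should leave both vinylogous esters intact.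

Step 8
Reactants: 17 (S)-3,5-diethoxy-6-[(R)-1-hydroxy-2-methylpropyl]-4-methyl-6-(3-methylbut-2-en-1-yl)cyclohexa-2,4-dien-1-one
Product: 18 (R)-3,5-diethoxy-4-methyl-6-(3-methylbut-2-en-1-yl)-6-(2-methylpropanoyl)cyclohexa-2,4-dien-1-one
Conditions: Dess–Martin periodinane (1.5 equiv), CH2Cl2, 0 to 23 °C
Reagents that add atoms: none
Why: Dess–Martin oxidation of a β-hydroxy ketone to the β-diketone under non-basic conditions; the controlling carbinol centre is erased and C-6 remains the only stereocentre (descriptor R only through the priority change), while the ring C–H is protected as part of a vinylogous ester.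

Step 9
Reactants: 18 (R)-3,5-diethoxy-4-methyl-6-(3-methylbut-2-en-1-yl)-6-(2-methylpropanoyl)cyclohexa-2,4-dien-1-one
Product: 19 (R)-3,5-dihydroxy-2-methyl-4-(3-methylbut-2-en-1-yl)-4-(2-methylpropanoyl)cyclohexa-2,5-dien-1-one (enol form of the trione)
Conditions: 1 M HCl, THF, 23 °C
Reagents that add atoms: water, O
Why: acid hydrolysis of the two vinylogous ethyl esters by addition–elimination; dilute acid at room temperature should spare the prenyl group, and the quaternary carbon cannot enolise, so its configuration is kept.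

Step 10
Reactants: 20 2-methyl-1-(2,4,6-trihydroxyphenyl)propan-1-one (phlorisobutyrophenone); 3 prenyl bromide
Product: 21 2-methyl-1-[2,4,6-trihydroxy-3-(3-methylbut-2-en-1-yl)phenyl]propan-1-one
Conditions: DBU (1.0 equiv), THF, 0 to 23 °C; 3 (0.9 equiv)
Reagents that add atoms: none
Why: C-alkylation of an acylphloroglucinol phenolate with an allylic bromide; a slight deficit of bromide should limit double prenylation, and the mono-prenyl product is separated from the rest.

Step 11
Reactants: 19 (R)-3,5-dihydroxy-2-methyl-4-(3-methylbut-2-en-1-yl)-4-(2-methylpropanoyl)cyclohexa-2,5-dien-1-one; 21 2-methyl-1-[2,4,6-trihydroxy-3-(3-methylbut-2-en-1-yl)phenyl]propan-1-one; 22 N,N-dimethylmethyleneiminium iodide (Eschenmoser's salt)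
Product: 25 (S)-3,5-dihydroxy-6-methyl-4-(3-methylbut-2-en-1-yl)-4-(2-methylpropanoyl)-2-{[2,4,6-trihydroxy-3-(3-methylbut-2-en-1-yl)-5-(2-methylpropanoyl)phenyl]methyl}cyclohexa-2,5-dien-1-one, via Mannich base 23 (not isolated), via quinone methide 24 (not isolated)
Conditions: 21, 22 (0.95 equiv), MeCN, 23 °C; then 19 (0.9 equiv), Et3N (2.2 equiv), 50 °C; 1 M HCl work-up
Reagents that add atoms: none
Why: Mannich aminomethylation of the single free aromatic position of 21, then thermal loss of dimethylamine to an ortho-quinone methide that should be intercepted in Michael fashion by the only nucleophilic ring carbon of 19; the quaternary stereocentre is not involved and 23 has no free ring position for self-condensation.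

Compound list
1 | ethyl 4-methyl-3-oxopentanoate | CCOC(=O)CC(=O)C(C)C | starting material
2 | ethyl (S)-3-hydroxy-4-methylpentanoate | CCOC(=O)C[C@H](O)C(C)C | intermediate
3 | prenyl bromide (1-bromo-3-methylbut-2-ene) | CC(C)=CCBr | starting material
4 | ethyl (2R,3R)-3-hydroxy-4-methyl-2-(3-methylbut-2-en-1-yl)pentanoate | CCOC(=O)[C@H](CC=C(C)C)[C@H](O)C(C)C | intermediate
5 | (2R,3R)-3-hydroxy-4-methyl-2-(3-methylbut-2-en-1-yl)pentanoic acid | OC(=O)[C@H](CC=C(C)C)[C@H](O)C(C)C | intermediate
6 | triethylsilyl (2R,3R)-4-methyl-2-(3-methylbut-2-en-1-yl)-3-(triethylsilyloxy)pentanoate | CC[Si](CC)(CC)OC(=O)[C@H](CC=C(C)C)[C@H](O[Si](CC)(CC)CC)C(C)C | intermediate (not isolated)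
7 | (2R,3R)-4-methyl-2-(3-methylbut-2-en-1-yl)-3-(triethylsilyloxy)pentanoic acid | OC(=O)[C@H](CC=C(C)C)[C@H](O[Si](CC)(CC)CC)C(C)C | intermediate
8 | 1-ethoxyprop-1-yne | CCOC#CC | starting material
9 | (2R,3R)-4-methyl-2-(3-methylbut-2-en-1-yl)-3-(triethylsilyloxy)pentanoyl chloride | ClC(=O)[C@H](CC=C(C)C)[C@H](O[Si](CC)(CC)CC)C(C)C | intermediate (not isolated)
10 | 5-methyl-2-[(R)-2-methyl-1-(triethylsilyloxy)propyl]hexa-1,4-dien-1-one (ketene) | O=C=C(CC=C(C)C)[C@H](O[Si](CC)(CC)CC)C(C)C | intermediate (not isolated)
11 | 3-ethoxy-2-methyl-4-(3-methylbut-2-en-1-yl)-4-[(R)-2-methyl-1-(triethylsilyloxy)propyl]cyclobut-2-en-1-one, both C-4 epimers | CCOC1=C(C)C(=O)C1(CC=C(C)C)[C@H](O[Si](CC)(CC)CC)C(C)C | intermediate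
12 | ethoxyacetylene | CCOC#C | starting material
13 | 3-ethoxy-2,7-dimethyl-4-[(R)-2-methyl-1-(triethylsilyloxy)propyl]octa-1,3,6-trien-1-one (vinylketene, both alkene geometries) | CCOC(=C(CC=C(C)C)[C@H](O[Si](CC)(CC)CC)C(C)C)C(C)=C=O | intermediate (not isolated)
14 | 3-ethoxy-4-{1-ethoxy-5-methyl-2-[(R)-2-methyl-1-(triethylsilyloxy)propyl]hexa-1,4-dien-1-yl}-4-methylcyclobut-2-en-1-one | CCOC1=CC(=O)C1(C)C(OCC)=C(CC=C(C)C)[C@H](O[Si](CC)(CC)CC)C(C)C | intermediate (not isolated)
15 | 3,5-diethoxy-4,9-dimethyl-6-[(R)-2-methyl-1-(triethylsilyloxy)propyl]deca-1,3,5,8-tetraen-1-one (dienylketene) | CCOC(C=C=O)=C(C)C(OCC)=C(CC=C(C)C)[C@H](O[Si](CC)(CC)CC)C(C)C | intermediate (not isolated)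
16 | (S)-3,5-diethoxy-4-methyl-6-(3-methylbut-2-en-1-yl)-6-[(R)-2-methyl-1-(triethylsilyloxy)propyl]cyclohexa-2,4-dien-1-one | CCOC1=CC(=O)[C@@](CC=C(C)C)([C@H](O[Si](CC)(CC)CC)C(C)C)C(OCC)=C1C | intermediate
17 | (S)-3,5-diethoxy-6-[(R)-1-hydroxy-2-methylpropyl]-4-methyl-6-(3-methylbut-2-en-1-yl)cyclohexa-2,4-dien-1-one | CCOC1=CC(=O)[C@@](CC=C(C)C)([C@H](O)C(C)C)C(OCC)=C1C | intermediate
18 | (R)-3,5-diethoxy-4-methyl-6-(3-methylbut-2-en-1-yl)-6-(2-methylpropanoyl)cyclohexa-2,4-dien-1-one | CCOC1=CC(=O)[C@@](CC=C(C)C)(C(=O)C(C)C)C(OCC)=C1C | intermediate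
19 | (R)-3,5-dihydroxy-2-methyl-4-(3-methylbut-2-en-1-yl)-4-(2-methylpropanoyl)cyclohexa-2,5-dien-1-one | O=C1C=C(O)[C@@](CC=C(C)C)(C(=O)C(C)C)C(O)=C1C | intermediate
20 | 2-methyl-1-(2,4,6-trihydroxyphenyl)propan-1-one (phlorisobutyrophenone) | CC(C)C(=O)c1c(O)cc(O)cc1O | starting material
21 | 2-methyl-1-[2,4,6-trihydroxy-3-(3-methylbut-2-en-1-yl)phenyl]propan-1-one | CC(C)C(=O)c1c(O)cc(O)c(CC=C(C)C)c1O | intermediate
22 | N,N-dimethylmethyleneiminium iodide (Eschenmoser's salt) | C=[N+](C)C.[I-] | starting material
23 | 1-[3-(dimethylaminomethyl)-2,4,6-trihydroxy-5-(3-methylbut-2-en-1-yl)phenyl]-2-methylpropan-1-one (Mannich base) | CC(C)C(=O)c1c(O)c(CN(C)C)c(O)c(CC=C(C)C)c1O | intermediate (not isolated)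
24 | 3,5-dihydroxy-6-methylidene-4-(3-methylbut-2-en-1-yl)-2-(2-methylpropanoyl)cyclohexa-2,4-dien-1-one (ortho-quinone methide) | C=C1C(=O)C(C(=O)C(C)C)=C(O)C(CC=C(C)C)=C1O | intermediate (not isolated)
25 | (S)-3,5-dihydroxy-6-methyl-4-(3-methylbut-2-en-1-yl)-4-(2-methylpropanoyl)-2-{[2,4,6-trihydroxy-3-(3-methylbut-2-en-1-yl)-5-(2-methylpropanoyl)phenyl]methyl}cyclohexa-2,5-dien-1-one (CNP0191741.1) | CC(C)=CCc1c(O)c(CC2=C(O)[C@@](CC=C(C)C)(C(=O)C(C)C)C(O)=C(C)C2=O)c(O)c(C(=O)C(C)C)c1O | target

Total step count: 11. Longest linear sequence: 10 (steps 1 to 9, then step 11).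

Steps most likely to fail

Step 6. The prenyl group may divert the vinylketene into an intramolecular ketene–alkene cycloaddition, or leave C-6 of the product by a Cope or retro-Claisen shift at the annulation temperature. Poor facial selectivity in the 6π closure would cost material but not purity. The fallback sets out from 11 and carries the double bond through the annulation in masked form. The prenyl alkene of 11 is epoxidised with dimethyldioxirane (acetone, 0 °C) to the cyclobutenone epoxide F1 (epoxide carbon as a mixture). F1 is heated with 12 as in step 6 to the dienone epoxide F2, which has no alkene for pericyclic side reactions. The double bond is then restored with triphenylphosphine selenide and trifluoroacetic acid (CH2Cl2, 23 °C), which comes back to the route at 16, where the C-6 epimers are separated.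

Step 7. Once the carbinol is free, retro-aldol loss of isobutyraldehyde with aromatisation of the ring may compete. The fallback sets out from 16 and replaces desilylation and oxidation by one oxidative cleavage: excess 2-iodoxybenzoic acid in DMSO at 23 °C should cleave the triethylsilyl ether and oxidise the alcohol as it forms, so that 17 never accumulates. It comes back to the route at 18 and makes no new compound (F0).

Step 11. The one-carbon bridge may scramble to the two symmetrical dimers, and the amine present may deacylate the quaternary carbon. The fallback reverses the roles of the two halves. It sets out from 19, whose only ring C–H is aminomethylated with 22 (Et3N, CH2Cl2, 0 °C) to the isolated trione Mannich base F3. F3 is then heated with 21 in dioxane (60 °C); the enone methide released from it should alkylate the one free aromatic carbon of 21, which comes back to the route at 25.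

Further compounds
F1 | step 6 | 4-[(3,3-dimethyloxiran-2-yl)methyl]-3-ethoxy-2-methyl-4-[(R)-2-methyl-1-(triethylsilyloxy)propyl]cyclobut-2-en-1-one | CCOC1=C(C)C(=O)C1(CC2OC2(C)C)[C@H](O[Si](CC)(CC)CC)C(C)C
F2 | step 6 | (S)-6-[(3,3-dimethyloxiran-2-yl)methyl]-3,5-diethoxy-4-methyl-6-[(R)-2-methyl-1-(triethylsilyloxy)propyl]cyclohexa-2,4-dien-1-one | CCOC1=CC(=O)[C@@](CC2OC2(C)C)([C@H](O[Si](CC)(CC)CC)C(C)C)C(OCC)=C1C
F0 | step 7 | none | none
F3 | step 11 | (S)-2-(dimethylaminomethyl)-3,5-dihydroxy-6-methyl-4-(3-methylbut-2-en-1-yl)-4-(2-methylpropanoyl)cyclohexa-2,5-dien-1-one | CN(C)CC1=C(O)[C@@](CC=C(C)C)(C(=O)C(C)C)C(O)=C(C)C1=O
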